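(The data are simulated for an exercise; the scatter is artificial.)

In the theta run at 5.00 d, the readings put 73.7% of the starting material consumed as product; I call this the fork chance, the chance that one consumed molecule ends as product (the selectivity), and I expected product to equal the fork chance times conversion.

in all of them: free enzyme 0.0061 mol%
- gamma: starting material 20 mM; second substrate 1.3 equiv; protic impurity 8 mM; temperature −2 °C; run made earlier
- beta: starting material 20 mM; second substrate 1.3 equiv; protic impurity 12 mM; temperature 14 °C; run made earlier
- theta: starting material 9.8 mM; second substrate 1.3 equiv; protic impurity 10 mM; temperature −2 °C; run made earlier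
- ash: starting material 5.0 mM; second substrate 1.30 equiv; protic impurity 6.00 mM; at −10 °C throughout; time 10 d
- oak: starting material 20 mM; second substrate 1.30 equiv; protic impurity 10.0 mM; at 20 °C until 3.0 d, from then on at −10 °C; time 10 d

| run | time / d | product / % | starting material / % |
|---|---|---|---|
| gamma | 1.67 | 25 | 76 |
| gamma | 2.50 | 30 | 62 |
| gamma | 4.00 | 43 | 48 |
| gamma | 6.00 | 50 | 36 |
| gamma | 8.00 | 56 | 27 |
| gamma | 15.0 | 73 | 10 |
| gamma | 25.0 | 81 | 1 |
| beta | 0.625 | 33 | 51 |
| beta | 0.833 | 44 | 39 |
| beta | 1.25 | 56 | 22 |
| beta | 2.08 | 68 | 9 |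
| beta | 3.00 | 75 | 0 |
| beta | 5.00 | 78 | 0 |
| beta | 8.00 | 77 | 0 |
| theta | 1.67 | 17 | 78 |
| theta | 5.00 | 42 | 43 |
| theta | 8.00 | 55 | 24 |
| theta | 15.0 | 68 | 6 |
| theta | 25.0 | 76 | 0 |

(standard deviation of a reading: 1.5 percentage points)

- where the amount of starting material changes, what is given in equivalents or mol% on it follows

1. which of the two ends with the higher amount of product, in percent of the starting material charged ("neither" if they lie within 2 percentage points) (ash / oak / neither)
2. product at the end, in percent of the starting material charged, ash
3. product at the end, in percent of the starting material charged, oak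

I took theta's value for ash because theta's [protic impurity]/[starting material], 1.02, stood nearest ash's 1.20. Reading the decay of starting material as first-order, I got 0.164 d⁻¹ from gamma and 1.21 d⁻¹ from beta. Ash's −10 °C lies below gamma by half the step from gamma to beta, so on a logarithmic scale I reckoned 0.0602 d⁻¹, which converts 45.2% in 10 d and gives ash 33.3%. Beta showed 0% starting material at 3.00 d, and oak's first stage is warmer at 20 °C, so I took oak as finished. Oak's ratio, 0.500, lies between gamma's and beta's, and the mean of their late readings gave me 79.9% for oak, more than my figure for ash.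

The forecast said oak, with 78% for oak and 28% for ash, where “only about 40% is converted”; its ash figure lay below mine.

The simulation gave 27.7% for ash and 78.4% for oak, so oak ended higher.

    free enzyme → unfolded enzyme (k = 1.45 × 10⁻⁴ h⁻¹, Ea = 267 kJ mol⁻¹)
    starting material + free enzyme ⇌ starting complex (K = 281 M⁻¹, k = 1.06 × 10⁵ M⁻¹ h⁻¹, Ea = 52.0 kJ mol⁻¹, ΔH = −41.0 kJ mol⁻¹)
    second substrate + starting complex ⇌ ternary complex (K = 43.4 M⁻¹, k = 9.03 × 10⁵ M⁻¹ h⁻¹, Ea = 35.0 kJ mol⁻¹, ΔH = −33.0 kJ mol⁻¹)
    2 ternary complex → spent catalyst (k = 1.44 × 10⁵ M⁻¹ h⁻¹, Ea = 51.0 kJ mol⁻¹)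
    ternary complex → free enzyme + product (k = 3230 h⁻¹, Ea = 77.0 kJ mol⁻¹)
    starting material + protic impurity → quenched substrate (k = 2.13 M⁻¹ h⁻¹, Ea = 70.0 kJ mol⁻¹)
    (constants at 20 °C)

In oak, the losing branch of the fork was starting material + protic impurity to quenched substrate: without that step, oak gave 99.6% instead of 78.4%. Ash converted 36.7%, and 75.5% of that was product, against the 73.7% I carried, while 63% of its starting material still stood unbound at the end. The same flask as ash run at 5 °C kept 13.8% starting material, so the fork chance promised 63.5% product, and that flask held 60.6%.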